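A direct plan would make the arene itself: an alkenyllithium would be added to dimethyl squarate A1 and the adduct O-methylated to cyclobutenone A2.
Thermal ring expansion of A2, acetal hydrolysis and Wittig lactonisation with Ph3P=C=C=O would give 6,7,8-trimethoxycoumarin A3.
AlCl3 would then have to cleave the C7 methyl ether alone to give isofraxidin A4; a Mitsunobu reaction with (2R,3S)-2,3-epoxynerol A5 would give epoxy ether A6, and aqueous acid would open the epoxide to the diol.
Its weakest steps would be these:
- The de novo construction of the benzene ring would spend about five steps to reach the plain trimethoxycoumarin A3 and add little complexity.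
- The mono-demethylation would leave the choice among three aryl methyl ethers, next to a Lewis-basic lactone, to the reagent.
- The acid hydrolysis of the trisubstituted epoxide would set C3' by attack of water on a tertiary, cation-like carbon, so partial retention, elimination or participation of the C6'=C7' alkene would be possible, and it would do so on the most advanced intermediate.

**Plan of the new route**
The retrosynthesis cuts C4–C4a of the pyranone (gold-catalysed hydroarylation of an aryl propiolate), then the ester bond O1–C2, the C8a–O1 bond (ortho-metalation and oxidation), and last the O7–C1' ether bond together with the C2'–O bond (Payne rearrangement of (2S,3R)-epoxynerol trapped by an aryloxide).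
The benzene ring is bought as 2,6-dimethoxyphenol: its hydroxyl is O7 from the start, and its two positions next to OMe are equivalent, so O1 can enter at one place only.
The side chain and both stereocentres are in place before any heterocycle exists; the pyranone is the only ring that is made and it arises last.
The key step is possible because C8 of the benzene ring carries OMe: O1 has a single free ortho carbon, C4a, which lies para to O7, so only one 6-endo closure can occur.
No arene is built and no methyl ether is cleaved; C3' keeps the C–O bond made in the epoxidation and C2' is inverted by an intramolecular SN2 step, so no stereocentre depends on a tertiary cation.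

Key step: step 6

Remark: coumarin numbering is used for the ring atoms and primed locants (C1'–C8') for the side chain in every intermediate; nerol, 2,6-dimethoxyphenol and propiolic acid are taken as purchased.

Step 1
Reactants: 1 nerol
Product: 2 [(2S,3R)-3-methyl-3-(4-methylpent-3-en-1-yl)oxiran-2-yl]methanol ((2S,3R)-2,3-epoxynerol)
Conditions: Ti(OiPr)4 (cat.), L-(+)-diethyl tartrate (cat.), t-BuOOH, 4 Å molecular sieves, CH2Cl2, −20 °C
Reagents that add atoms: tert-butyl hydroperoxide, CC(C)(C)OO
Why: Sharpless asymmetric epoxidation: the titanium tartrate complex binds the allylic hydroxyl and delivers oxygen to one face of the C2'=C3' bond only, L-(+)-tartrate setting both centres as (2S,3R) on this Z-allylic alcohol and leaving the isolated C6'=C7' alkene alone, and the C3'–O bond made here is kept to the end.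

Step 2
Reactants: 2 (2S,3R)-2,3-epoxynerol; 3 2,6-dimethoxyphenol
Product: 5 (2R,3R)-1-(2,6-dimethoxyphenoxy)-3,7-dimethyloct-6-ene-2,3-diol, via terminal epoxy alcohol 4 (not isolated)
Conditions: t-BuOK (slight excess over 3), t-BuOH, N2, 80 °C; then H2O
Reagents that add atoms: none
Why: Payne rearrangement with trapping at C1': under anhydrous base the C1' alkoxide displaces the epoxide oxygen at C2' from the rear (intramolecular SN2, so C2' is inverted while C3' keeps its oxygen and configuration), and the aryloxide, the only good nucleophile present, opens the minor but far more reactive terminal epoxide 4 at its CH2 group, which drains the equilibrium towards the (2R,3R)-diol ether.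

Step 3
Reactants: 5 (2R,3R)-1-(2,6-dimethoxyphenoxy)-3,7-dimethyloct-6-ene-2,3-diol
Product: 6 (4R,5R)-5-[(2,6-dimethoxyphenoxy)methyl]-2,2,4-trimethyl-4-(4-methylpent-3-en-1-yl)-1,3-dioxolane
Conditions: Me2C(OMe)2, PPTS (cat.), CH2Cl2, rt
Reagents that add atoms: 2,2-dimethoxypropane, COC(C)(C)OC
Why: Acid-catalysed acetal exchange closes the five-membered isopropylidene acetal over the secondary and tertiary hydroxyls without breaking either carbinol C–O bond, which masks the diol for the organolithium and acylation steps.

Step 4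
Reactants: 6 (4R,5R)-5-[(2,6-dimethoxyphenoxy)methyl]-2,2,4-trimethyl-4-(4-methylpent-3-en-1-yl)-1,3-dioxolane
Product: 9 2,4-dimethoxy-3-{[(4R,5R)-2,2,4-trimethyl-4-(4-methylpent-3-en-1-yl)-1,3-dioxolan-5-yl]methoxy}phenol, via aryllithium 7 (not isolated), via dimethyl arylboronate 8 (not isolated)
Conditions: n-BuLi, TMEDA, THF, 0 °C; B(OMe)3, −78 °C → rt; then 30% H2O2, 0 °C → rt
Reagents that add atoms: hydrogen peroxide, OO
Why: Directed ortho-metalation: the methoxy oxygens guide n-BuLi to the ring carbon next to OMe, the two such carbons being equivalent by the symmetry of the 2,6-dimethoxyphenyl ether, and borylation followed by the peroxide-induced 1,2-shift of the aryl group from boron to oxygen places the future O1 there under conditions that do not epoxidise an isolated alkene.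

Step 5
Reactants: 9 2,4-dimethoxy-3-{[(4R,5R)-2,2,4-trimethyl-4-(4-methylpent-3-en-1-yl)-1,3-dioxolan-5-yl]methoxy}phenol; 10 propiolic acid
Product: 11 2,4-dimethoxy-3-{[(4R,5R)-2,2,4-trimethyl-4-(4-methylpent-3-en-1-yl)-1,3-dioxolan-5-yl]methoxy}phenyl prop-2-ynoate
Conditions: DCC, DMAP (2 mol %), CH2Cl2, 0 °C
Reagents that add atoms: none
Why: Steglich esterification with a carbodiimide acylates the only free hydroxyl, the phenol, at 0 °C under nearly neutral conditions, which avoids the base-induced conjugate addition that aryl propiolates suffer.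

Step 6
Reactants: 11 2,4-dimethoxy-3-{[(4R,5R)-2,2,4-trimethyl-4-(4-methylpent-3-en-1-yl)-1,3-dioxolan-5-yl]methoxy}phenyl prop-2-ynoate
Product: 12 6,8-dimethoxy-7-{[(4R,5R)-2,2,4-trimethyl-4-(4-methylpent-3-en-1-yl)-1,3-dioxolan-5-yl]methoxy}-2H-chromen-2-one
Conditions: [(t-Bu)2(2-biphenylyl)P]Au(NCMe)SbF6 (3 mol %), ClCH2CH2Cl (dry), rt → 50 °C
Reagents that add atoms: none
Why: The cationic monovalent gold complex binds the terminal alkyne of the s-trans ester rotamer, the arene carbon ortho to the ester oxygen (future C4a) attacks the terminal alkyne carbon (future C4) anti to gold in a Friedel–Crafts step, loss of the ring proton restores the arene, and protodeauration at C3 releases the coumarin and the catalyst. The closest known reaction type is the gold- or palladium-catalysed intramolecular hydroarylation of aryl alkynoates to coumarins. The pyranone ring is closed in the 6-endo-dig mode through the single new C4–C4a bond, the O1–C2 bond being already present as the ester. No stereocentre is created; the (4R,5R)-dioxolane is a bystander in the neutral aprotic medium, and the isolated trisubstituted alkene, remote from the alkyne and a poorer ligand for gold, should not compete. The selectivity needed is ortho (C4a) against ipso (C8a, para to the C6 methoxy group) attack: O1 has one free ortho carbon only, C8 being blocked by OMe, that carbon is para to O7, and an ipso adduct has no proton to lose, so without water it should either revert or reach the same coumarin by 1,2-shift of the vinyl carbon to C4a.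

Step 7
Reactants: 12 6,8-dimethoxy-7-{[(4R,5R)-2,2,4-trimethyl-4-(4-methylpent-3-en-1-yl)-1,3-dioxolan-5-yl]methoxy}-2H-chromen-2-one
Product: 13 7-{[(2R,3R)-2,3-dihydroxy-3,7-dimethyloct-6-en-1-yl]oxy}-6,8-dimethoxy-2H-chromen-2-one
Conditions: AcOH/H2O (4:1), 40 °C
Reagents that add atoms: none
Why: Mild acid hydrolysis of the isopropylidene acetal goes through cleavage at the acetal carbon, so both carbinol C–O bonds and the (2'R,3'R) configuration are kept, and dilute acetic acid should spare the lactone, the aryl ethers and the trisubstituted alkene.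

## Compound list

1 | nerol ((2Z)-3,7-dimethylocta-2,6-dien-1-ol) | OC/C=C(C)\CCC=C(C)C | starting material
2 | [(2S,3R)-3-methyl-3-(4-methylpent-3-en-1-yl)oxiran-2-yl]methanol ((2S,3R)-2,3-epoxynerol) | OC[C@@H]1O[C@]1(C)CCC=C(C)C | intermediate
3 | 2,6-dimethoxyphenol | COc1cccc(OC)c1O | starting material
4 | (2R)-6-methyl-2-[(2R)-oxiran-2-yl]hept-5-en-2-ol ((2R,3R)-1,2-epoxy-3,7-dimethyloct-6-en-3-ol, present as its potassium alkoxide) | C1O[C@H]1[C@](C)(O)CCC=C(C)C | intermediate
5 | (2R,3R)-1-(2,6-dimethoxyphenoxy)-3,7-dimethyloct-6-ene-2,3-diol | COc1cccc(OC)c1OC[C@@H](O)[C@](C)(O)CCC=C(C)C | intermediate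
6 | (4R,5R)-5-[(2,6-dimethoxyphenoxy)methyl]-2,2,4-trimethyl-4-(4-methylpent-3-en-1-yl)-1,3-dioxolane | COc1cccc(OC)c1OC[C@H]1OC(C)(C)O[C@]1(C)CCC=C(C)C | intermediate
7 | (2,4-dimethoxy-3-{[(4R,5R)-2,2,4-trimethyl-4-(4-methylpent-3-en-1-yl)-1,3-dioxolan-5-yl]methoxy}phenyl)lithium | [Li]c1ccc(OC)c(OC[C@H]2OC(C)(C)O[C@]2(C)CCC=C(C)C)c1OC | intermediate
8 | dimethyl (2,4-dimethoxy-3-{[(4R,5R)-2,2,4-trimethyl-4-(4-methylpent-3-en-1-yl)-1,3-dioxolan-5-yl]methoxy}phenyl)boronate | COB(OC)c1ccc(OC)c(OC[C@H]2OC(C)(C)O[C@]2(C)CCC=C(C)C)c1OC | intermediate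
9 | 2,4-dimethoxy-3-{[(4R,5R)-2,2,4-trimethyl-4-(4-methylpent-3-en-1-yl)-1,3-dioxolan-5-yl]methoxy}phenol | COc1ccc(O)c(OC)c1OC[C@H]1OC(C)(C)O[C@]1(C)CCC=C(C)C | intermediate
10 | propiolic acid (prop-2-ynoic acid) | C#CC(=O)O | starting material
11 | 2,4-dimethoxy-3-{[(4R,5R)-2,2,4-trimethyl-4-(4-methylpent-3-en-1-yl)-1,3-dioxolan-5-yl]methoxy}phenyl prop-2-ynoate | C#CC(=O)Oc1ccc(OC)c(OC[C@H]2OC(C)(C)O[C@]2(C)CCC=C(C)C)c1OC | intermediate
12 | 6,8-dimethoxy-7-{[(4R,5R)-2,2,4-trimethyl-4-(4-methylpent-3-en-1-yl)-1,3-dioxolan-5-yl]methoxy}-2H-chromen-2-one | COc1cc2ccc(=O)oc2c(OC)c1OC[C@H]1OC(C)(C)O[C@]1(C)CCC=C(C)C | intermediate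
13 | 7-{[(2R,3R)-2,3-dihydroxy-3,7-dimethyloct-6-en-1-yl]oxy}-6,8-dimethoxy-2H-chromen-2-one | COc1cc2ccc(=O)oc2c(OC)c1OC[C@@H](O)[C@](C)(O)CCC=C(C)C | target

Total step count: 7. Longest linear sequence: 7 steps (1 → 13).

Steps most likely to fail:

Step 6 (key step). The gold-activated alkyne may attack the ipso carbon C8a, which is para to the C6 methoxy group, and the spiro cation may then lose a methyl group to traces of water and end as a dearomatised spirolactone; closure at the only moderately activated C4a may also be slow. The fallback sets out from phenol 9 and comes back at coumarin 12. Phenol 9 would be formylated at its only free ortho position (MgCl2, Et3N, paraformaldehyde, MeCN, reflux) to give 2-hydroxy-3,5-dimethoxy-4-{[(4R,5R)-2,2,4-trimethyl-4-(4-methylpent-3-en-1-yl)-1,3-dioxolan-5-yl]methoxy}benzaldehyde F1. Heating F1 with Ph3P=C=C=O in toluene (O-acylation of the phenol, then intramolecular Wittig reaction with the formyl group) would close the pyranone and give 12.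

Step 2. The hindered aryloxide may intercept the minor terminal epoxide too slowly, so that alkoxide-initiated oligomerisation of the epoxides takes over. The fallback sets out from epoxide 2 and comes back at diol 5. Epoxide 2 would be opened under aqueous Payne conditions (NaOH, t-BuOH/H2O, 75 °C) to (2R,3R)-3,7-dimethyloct-6-ene-1,2,3-triol F2. Its primary hydroxyl would be sulfonylated selectively (TsCl, Et3N, Bu2SnO cat., CH2Cl2) to (2R,3R)-2,3-dihydroxy-3,7-dimethyloct-6-en-1-yl 4-methylbenzenesulfonate F3. Treating F3 with phenol 3 and K2CO3 in DMF at 70 °C, where the terminal epoxide forms by ring closure and is opened by the aryloxide, would give 5.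

Step 4. Deprotonation next to the aryl ether oxygen (OCH2) or at allylic positions of the side chain may compete with ring lithiation, or lithiation may stay incomplete. The fallback sets out from epoxide 2 and comes back at phenol 9; the oxygen would come from a formyl group already in place instead of from metalation. Epoxide 2 would be combined under the conditions of step 2 with 3-hydroxy-2,4-dimethoxybenzaldehyde F4 (taken as purchased) to give 3-{[(2R,3R)-2,3-dihydroxy-3,7-dimethyloct-6-en-1-yl]oxy}-2,4-dimethoxybenzaldehyde F5. The diol would be protected as in step 3 to give 2,4-dimethoxy-3-{[(4R,5R)-2,2,4-trimethyl-4-(4-methylpent-3-en-1-yl)-1,3-dioxolan-5-yl]methoxy}benzaldehyde F6. Dakin oxidation (30% H2O2, B(OH)3, THF, rt; hydrogen peroxide alone should not epoxidise the isolated alkene) would give 2,4-dimethoxy-3-{[(4R,5R)-2,2,4-trimethyl-4-(4-methylpent-3-en-1-yl)-1,3-dioxolan-5-yl]methoxy}phenyl formate F7, and its methanolysis (K2CO3, MeOH, rt) would give 9.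

Further compounds

F1 | step 6 | 2-hydroxy-3,5-dimethoxy-4-{[(4R,5R)-2,2,4-trimethyl-4-(4-methylpent-3-en-1-yl)-1,3-dioxolan-5-yl]methoxy}benzaldehyde | O=Cc1cc(OC)c(OC[C@H]2OC(C)(C)O[C@]2(C)CCC=C(C)C)c(OC)c1O
F2 | step 2 | (2R,3R)-3,7-dimethyloct-6-ene-1,2,3-triol | OC[C@@H](O)[C@](C)(O)CCC=C(C)C
F3 | step 2 | (2R,3R)-2,3-dihydroxy-3,7-dimethyloct-6-en-1-yl 4-methylbenzenesulfonate | Cc1ccc(cc1)S(=O)(=O)OC[C@@H](O)[C@](C)(O)CCC=C(C)C
F4 | step 4 | 3-hydroxy-2,4-dimethoxybenzaldehyde | O=Cc1ccc(OC)c(O)c1OC
F5 | step 4 | 3-{[(2R,3R)-2,3-dihydroxy-3,7-dimethyloct-6-en-1-yl]oxy}-2,4-dimethoxybenzaldehyde | O=Cc1ccc(OC)c(OC[C@@H](O)[C@](C)(O)CCC=C(C)C)c1OC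
F6 | step 4 | 2,4-dimethoxy-3-{[(4R,5R)-2,2,4-trimethyl-4-(4-methylpent-3-en-1-yl)-1,3-dioxolan-5-yl]methoxy}benzaldehyde | O=Cc1ccc(OC)c(OC[C@H]2OC(C)(C)O[C@]2(C)CCC=C(C)C)c1OC
F7 | step 4 | 2,4-dimethoxy-3-{[(4R,5R)-2,2,4-trimethyl-4-(4-methylpent-3-en-1-yl)-1,3-dioxolan-5-yl]methoxy}phenyl formate | O=COc1ccc(OC)c(OC[C@H]2OC(C)(C)O[C@]2(C)CCC=C(C)C)c1OC
A1 | direct plan | dimethyl squarate (3,4-dimethoxycyclobut-3-ene-1,2-dione) | COC1=C(OC)C(=O)C1=O
A2 | direct plan | 4-[(E)-3,3-diethoxyprop-1-enyl]-2,3,4-trimethoxycyclobut-2-en-1-one (racemic) | O=C1C(OC)=C(OC)C1(OC)/C=C/C(OCC)OCC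
A3 | direct plan | 6,7,8-trimethoxy-2H-chromen-2-one | COc1cc2ccc(=O)oc2c(OC)c1OC
A4 | direct plan | 7-hydroxy-6,8-dimethoxy-2H-chromen-2-one (isofraxidin) | COc1cc2ccc(=O)oc2c(OC)c1O
A5 | direct plan | [(2R,3S)-3-methyl-3-(4-methylpent-3-en-1-yl)oxiran-2-yl]methanol ((2R,3S)-2,3-epoxynerol) | OC[C@H]1O[C@@]1(C)CCC=C(C)C
A6 | direct plan | 6,8-dimethoxy-7-{[(2R,3S)-3-methyl-3-(4-methylpent-3-en-1-yl)oxiran-2-yl]methoxy}-2H-chromen-2-one | COc1cc2ccc(=O)oc2c(OC)c1OC[C@H]1O[C@@]1(C)CCC=C(C)C
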